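Start from what stays unreacted: starting material left in the vessel can meet intermediate A and go to side product B, so reckon that leftover concentration first.

    starting material ⇌ intermediate A (K1 = 1.1, k1 = 0.0041 s⁻¹)
    starting material + intermediate A → side product B (k2 = 0.13 L mol⁻¹ s⁻¹)
    intermediate B → side product A (k3 = 0.0017 s⁻¹)
    starting material → intermediate B (k4 = 9.9 × 10⁻⁴ s⁻¹)
    intermediate A → target (k5 = 9.8 × 10⁻⁴ s⁻¹)

| flask | starting material | remark | time |
|---|---|---|---|
| alpha | 0.076 M | one stirred flow tank at steady state, fed with the mixture as stated, mean residence time 80 min |  |
| epsilon | 0.076 M | plug flow through a tube for 80 min, no back-mixing | 80 min |
| eta | 0.076 M | everything together in a closed stirred flask, run for 80 min | 80 min |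

1. the set-up with the highest amount of target at the outlet or at the end, in percent of the starting material put in ("none" if the first two lie within 2 percentage points) (alpha / epsilon / eta / none)
2. amount of target at the outlet or at the end, in percent of the starting material put in, alpha
3. amount of target at the outlet or at the end, in percent of the starting material put in, epsilon
4. amount of target at the outlet or at the end, in percent of the starting material put in, eta

- percent here means starting material units held: one side product B counts as two
- the stated concentrations are those of everything mixed, before any reaction; amounts are the same in each set-up
- run time (epsilon): 80 min

Take alpha first. Define the ratio as intermediate A per starting material in the tank. Its balance makes the ratio the forward constant divided by the sum of four removals: the way back, the step to target, the step with starting material, and the outflow. The feed balance then gives starting material from the ratio. Each needs the other, so begin at equilibrium and go round: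

- First round: ratio 1.1, starting material 0.00425 M, target 29.0%.
- Second round: ratio 0.750, starting material 0.00513 M, target 23.8%.
- Third round: ratio 0.734, starting material 0.00518 M, target 23.5%.

Read down the lines. The ratio falls below equilibrium because the step to target, the step with starting material and the outflow together add 0.104 min⁻¹ to the way back's 0.224 min⁻¹. The last round moves target by 0.30 percentage points, so stop there.

Now take the third line's ratio and define the even-loss concentration: the starting material level at which loss to side product B equals the two first-order exits, 0.00895 M. Target's share of the first-order exits is 42.1%. For epsilon and eta, which share one time course, assume the same ratio. The split charge starts 4.89 times above the even-loss concentration, and that share is multiplied by the logarithm of one plus this figure, divided by the figure. That gives 15.3%.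

The forecast says alpha, with 23.5% (22.5% to 24.5%) for alpha, and 15% and 15% (each 13.5% to 16.5%) for epsilon and eta, on the ground that “the stirred tank's immediate dilution keeps concentrations low”.

The simulation gives 23.5% in alpha, 15.5% in epsilon and 15.5% in eta, so alpha leads. The tank holds 0.00518 M of starting material, 0.579 of the even-loss concentration. Take the neighbour of eta charged with 0.019 M: it starts 1.22 times above the even-loss concentration, and the same reckoning gives 27.5% target. That flask gives 29.4%, with side product A at 37.8% and side product B at 32.1%.

The numbers come from no measurement.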